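## Retrosynthetic overview

1. The nine-membered oxonene is closed last by ring-closing metathesis at C6=C7, after butanoylation of the C4 alcohol 17.
2. Key disconnection: the C3–O16 bond. Hydroxy Z-olefin 15 undergoes a vanadium-directed epoxidation and 7-exo ether closure that forms the oxepane and sets C3 and C4.
3. 15 comes from Diels–Alder lactone 10 by C9 methallylation of the lactol acetate (2,5-cis tetrahydrofuran) and Saegusa oxidation to the C11=C12 enone.
4. 10 comes from a Diels–Alder reaction of butenolide 6 (C2 from L-glutamic acid lactone; Z-olefin by Wittig) with 2-silyloxydiene 9 (C15 from (R)-β-methyl-γ-butyrolactone).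
5. Ring order: tetrahydrofuran (chiral-pool lactone) → cyclohexene (Diels–Alder) → oxepane (C–O closure) → oxonene (metathesis).

Assumption: enantiopure lactones 1 and 7 are bought as catalogue chiral-pool materials (7 is available but not cheap). Locants C1–C16 are those of the target (eunicellane numbering): C1/C10 ring fusion, C2/C9 the carbons on the tetrahydrofuran oxygen, C3 (Me, O16), C4 (O-acyl), C6=C7(Me), C11(Me)=C12, C13 (C=O), C14, C15 (Me), C16 (OCH2). Stereodescriptors were assigned by hand from the SMILES.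

## Route

Step 1
Reactants: 1 (S)-5-oxotetrahydrofuran-2-carboxylic acid
Product: 3 (S)-5-acetyldihydrofuran-2(3H)-one, via acid chloride 2 (not isolated)
Conditions: (COCl)2, cat. DMF, CH2Cl2, 0→23 °C; then MeMgBr (1.05 equiv), Fe(acac)3 (3 mol %), THF, −78 °C
Reagents that add atoms: methylmagnesium bromide, C[Mg]Br
Why: Iron-catalysed Grignard acylation of the acid chloride (Fürstner-type ketone synthesis) stops at the methyl ketone at −78 °C and leaves the lactone and the C2 stereocentre (from L-glutamic acid) untouched.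

Step 2
Reactants: 3 (S)-5-acetyldihydrofuran-2(3H)-one
Product: 4 (S)-5-[(2Z)-hexa-2,5-dien-2-yl]dihydrofuran-2(3H)-one
Conditions: Ph3P(CH2CH2CH=CH2)Br, KN(SiMe3)2, THF, 0 °C; then 3, −78→−20 °C
Reagents that add atoms: (but-3-en-1-yl)triphenylphosphonium bromide, [Br-].C=CCC[P+](c1ccccc1)(c1ccccc1)c1ccccc1
Why: Wittig olefination of an α-oxygenated methyl ketone with a non-stabilised ylide is Z-selective (the oxygen-bearing carbon ends cis to the new chain) and the ketone reacts much faster than the lactone, which sets the (3Z)-olefin.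

Step 3
Reactants: 4 (S)-5-[(2Z)-hexa-2,5-dien-2-yl]dihydrofuran-2(3H)-one
Product: 6 (S)-5-[(2Z)-hexa-2,5-dien-2-yl]furan-2(5H)-one, via α-phenylselanyl lactone 5 (not isolated)
Conditions: LiN(SiMe3)2, THF, −78 °C; PhSeBr; then NaIO4, NaHCO3, THF/H2O, 23 °C
Reagents that add atoms: none
Why: Lactone enolate selenenylation and selenoxide syn-elimination introduce the C1=C10 double bond without touching C2; periodate is used so that no peracid can epoxidise the electron-rich olefin.

Step 4
Reactants: 7 (R)-4-methyldihydrofuran-2(3H)-one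
Product: 8 (2R,5E)-1-hydroxy-2-methylhept-5-en-4-one
Conditions: (E)-MeCH=CHBr, t-BuLi (2 equiv), Et2O, −78 °C; then 7, THF, −78 °C; aq. NH4Cl at −78 °C
Reagents that add atoms: (E)-1-bromoprop-1-ene, C/C=C/Br
Why: 1,2-Addition of an alkenyllithium (from stereoretentive Li–Br exchange) to the γ-lactone stops at the lithium hemiketal at −78 °C, so the E-enone is released only on quench; C15 comes from the chiral pool.

Step 5
Reactants: 8 (2R,5E)-1-hydroxy-2-methylhept-5-en-4-one
Product: 9 (2R,3Z,5E)-1,4-bis(tert-butyldimethylsilyloxy)-2-methylhepta-3,5-diene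
Conditions: TBSOTf (2.3 equiv), Et3N, CH2Cl2, −78→0 °C
Reagents that add atoms: tert-butyldimethylsilyl trifluoromethanesulfonate, CC(C)(C)[Si](C)(C)OS(=O)(=O)C(F)(F)F
Why: Soft enolisation (silyl triflate/amine) at the α′-methylene gives the cross-conjugated 2-silyloxydiene as the Z enol ether while the primary alcohol is silylated.

Step 6
Reactants: 6 (S)-5-[(2Z)-hexa-2,5-dien-2-yl]furan-2(5H)-one; 9 (2R,3Z,5E)-1,4-bis(tert-butyldimethylsilyloxy)-2-methylhepta-3,5-diene
Product: 10 Diels–Alder lactone (1S,2S,10R,11R,14R,15R)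
Conditions: PhMe (0.5 M), 2,6-di-tert-butyl-4-methylphenol (cat.), 150 °C, sealed tube, 48 h
Reagents that add atoms: none
Why: Thermal Diels–Alder reaction in which the 2-silyloxydiene adds to the butenolide face anti to the C2 chain with its silyloxy-bearing terminus C14 on the β-carbon C1; the endo transition state with both diene end groups outside gives the all-cis H1/H10/H14 (and H11) array.

Step 7
Reactants: 10 Diels–Alder lactone (1S,2S,10R,11R,14R,15R)
Product: 12 lactol acetate (C9 anomers), via aluminium lactolate 11 (not isolated)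
Conditions: i-Bu2AlH, CH2Cl2, −78 °C; then pyridine, DMAP, Ac2O, −78→0 °C
Reagents that add atoms: acetic anhydride, CC(=O)OC(C)=O
Why: Half-reduction of the γ-lactone and in situ acetylation of the aluminium lactolate (reductive acetylation) gives the α-acetoxy ether without ring opening; the silyl ether and silyl enol ether are inert.

Step 8
Reactants: 12 lactol acetate (C9 anomers)
Product: 13 9-methallyl tetrahydrofuran (1R,2S,9S,10R,11S,14R,15R)
Conditions: CH2=C(Me)CH2SiMe3 (3 equiv), TMSOTf (0.2 equiv), 2,6-di-tert-butyl-4-methylpyridine, CH2Cl2, −78 °C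
Reagents that add atoms: trimethyl(2-methylprop-2-en-1-yl)silane, CC(=C)C[Si](C)(C)C
Why: Hosomi–Sakurai allylation of the cyclic oxocarbenium ion, with attack on the convex face of the cis-fused bicycle anti to the C10–C11 bond, gives the 2,5-cis tetrahydrofuran and sets C9; the hindered pyridine protects the silyl enol ether from adventitious acid.

Step 9
Reactants: 13 9-methallyl tetrahydrofuran (1R,2S,9S,10R,11S,14R,15R)
Product: 15 hydroxy enone (1R,2S,9S,10S,14R,15R; 3Z), via enone silyl ether 14 (not isolated)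
Conditions: Pd(OAc)2 (1.2 equiv), MeCN, 40 °C; then 48% aq. HF, 0 °C
Reagents that add atoms: none
Why: Saegusa–Ito oxidation, in which the regiodefined enol silyl ether gives a divalent palladium enolate that loses the C11 hydride to form the C11=C12 enone (erasing C11); aqueous HF then cleaves the primary silyl ether under non-basic conditions that spare C14.

Step 10
Reactants: 15 hydroxy enone (1R,2S,9S,10S,14R,15R; 3Z)
Product: 17 oxepane alcohol (1R,2S,3S,4R,9S,10S,14R,15R), via (3R,4R)-epoxide 16 (not isolated)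
Conditions: VO(acac)2 (10 mol %), t-BuOOH (1.5 equiv, decane), PhMe, 0→23 °C; then AcOH (1 equiv), 23 °C
Reagents that add atoms: tert-butyl hydroperoxide, CC(C)(C)OO
Why: Proposed new method: hydroxyl-directed vanadium-catalysed epoxidation/7-exo cycloetherification of a 6-en-1-ol (oxepane-forming oxidative cyclisation); the C16 alkoxide binds the pentavalent vanadium tert-butylperoxo centre and, anchored through C14–C1 next to C2, reaches only the C3=C4 olefin, delivering oxygen to the face syn to C1 in the A(1,3)-locked rotamer (H2 eclipsing C4–C5) to give the (3R,4R)-epoxide while the unbound vinyl, methallyl and enone olefins stay inert, and the activated epoxide is then opened with inversion at tertiary C3 by O16, which closes the oxepane, sets C3 and leaves the C4 hydroxyl; closest known reaction type: VO(acac)2/t-BuOOH oxidative cyclisation of 4-en-1-ols to 2-(1-hydroxyalkyl)tetrahydrofurans and directed epoxidation of homoallylic alcohols, which to my knowledge has not been shown for 6-en-1-ols or oxepane closure.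

Step 11
Reactants: 17 oxepane alcohol (1R,2S,3S,4R,9S,10S,14R,15R)
Product: 18 oxepane butanoate (1R,2S,3S,4R,9S,10S,14R,15R)
Conditions: (n-PrCO)2O (3 equiv), DMAP (0.2 equiv), pyridine, CH2Cl2, 23 °C
Reagents that add atoms: butanoic anhydride, CCCC(=O)OC(=O)CCC
Why: DMAP-catalysed acylation of the only free hydroxyl; the tertiary ether and enone are unaffected and the weakly basic medium should not epimerise C14.

Step 12
Reactants: 18 oxepane butanoate (1R,2S,3S,4R,9S,10S,14R,15R)
Product: 19 target CNP0271677.1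
Conditions: second-generation Hoveyda–Grubbs catalyst RuCl2(H2IMes)(=CH–C6H4-2-O-i-Pr) (10 mol %), 1,4-benzoquinone (20 mol %), PhMe (1 mM), 90 °C
Reagents that add atoms: none
Why: Ring-closing metathesis between the vinyl and methallyl groups held cis on the tetrahydrofuran closes the nine-membered oxonene, whose ring size enforces the Z trisubstituted C6=C7 olefin; benzoquinone suppresses olefin migration.

## Compound list

1 | (S)-5-oxotetrahydrofuran-2-carboxylic acid | O=C1O[C@H](C(=O)O)CC1 | starting material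
2 | (S)-5-oxotetrahydrofuran-2-carbonyl chloride | O=C1O[C@H](C(=O)Cl)CC1 | intermediate
3 | (S)-5-acetyldihydrofuran-2(3H)-one | O=C1O[C@H](C(C)=O)CC1 | intermediate
4 | (S)-5-[(2Z)-hexa-2,5-dien-2-yl]dihydrofuran-2(3H)-one | O=C1O[C@H](/C(C)=C\CC=C)CC1 | intermediate
5 | (5S)-5-[(2Z)-hexa-2,5-dien-2-yl]-3-(phenylselanyl)dihydrofuran-2(3H)-one (C3 epimers) | O=C1O[C@H](/C(C)=C\CC=C)CC1[Se]c1ccccc1 | intermediate
6 | (S)-5-[(2Z)-hexa-2,5-dien-2-yl]furan-2(5H)-one | O=C1O[C@H](/C(C)=C\CC=C)C=C1 | intermediate
7 | (R)-4-methyldihydrofuran-2(3H)-one | O=C1C[C@@H](C)CO1 | starting material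
8 | (2R,5E)-1-hydroxy-2-methylhept-5-en-4-one | OC[C@H](C)CC(=O)/C=C/C | intermediate
9 | (2R,3Z,5E)-1,4-bis(tert-butyldimethylsilyloxy)-2-methylhepta-3,5-diene | CC(C)(C)[Si](C)(C)OC[C@H](C)/C=C(O[Si](C)(C)C(C)(C)C)/C=C/C | intermediate
10 | Diels–Alder lactone: γ-lactone (C9=O, ring O on C2) cis-fused to a cyclohexene bearing 13-OTBS (C12=C13 enol ether), 11-Me, the 14-[(2R)-1-(TBS-oxy)propan-2-yl] arm and 2-[(2Z)-hexa-2,5-dien-2-yl]; H1, H10, H11, H14 all cis and syn to the C2 chain; (1S,2S,10R,11R,14R,15R) | CC(C)(C)[Si](C)(C)OC[C@H](C)[C@H]2C(O[Si](C)(C)C(C)(C)C)=C[C@@H](C)[C@H]3C(=O)O[C@H](/C(C)=C\CC=C)[C@@H]23 | intermediate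
11 | diisobutylaluminium lactolate of 10 (O–Al on C9, C9 epimers) | CC(C)(C)[Si](C)(C)OC[C@H](C)[C@H]2C(O[Si](C)(C)C(C)(C)C)=C[C@@H](C)[C@H]3C(O[Al](CC(C)C)CC(C)C)O[C@H](/C(C)=C\CC=C)[C@@H]23 | intermediate
12 | lactol acetate of 10 (9-OAc, C9 anomers); (1S,2S,10R,11R,14R,15R) | CC(C)(C)[Si](C)(C)OC[C@H](C)[C@H]2C(O[Si](C)(C)C(C)(C)C)=C[C@@H](C)[C@H]3C(OC(C)=O)O[C@H](/C(C)=C\CC=C)[C@@H]23 | intermediate
13 | 9-methallyl tetrahydrofuran: 2,5-cis (Z-dienyl on C2, 2-methylallyl on C9), 13-OTBS enol ether, 16-OTBS; (1R,2S,9S,10R,11S,14R,15R) | CC(C)(C)[Si](C)(C)OC[C@H](C)[C@H]2C(O[Si](C)(C)C(C)(C)C)=C[C@@H](C)[C@H]3[C@H](CC(C)=C)O[C@H](/C(C)=C\CC=C)[C@@H]23 | intermediate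
14 | enone silyl ether: C11=C12 13-enone, 16-OTBS; (1R,2S,9S,10S,14R,15R; 3Z) | CC(C)(C)[Si](C)(C)OC[C@H](C)[C@H]2C(=O)C=C(C)[C@H]3[C@H](CC(C)=C)O[C@H](/C(C)=C\CC=C)[C@@H]23 | intermediate
15 | hydroxy enone: as 14 with free 16-OH; (1R,2S,9S,10S,14R,15R; 3Z) | OC[C@H](C)[C@H]2C(=O)C=C(C)[C@H]3[C@H](CC(C)=C)O[C@H](/C(C)=C\CC=C)[C@@H]23 | intermediate
16 | (3R,4R)-3,4-epoxide of 15 (cis-epoxide, oxygen on the face syn to C1) | OC[C@H](C)[C@H]2C(=O)C=C(C)[C@H]3[C@H](CC(C)=C)O[C@H]([C@]4(C)O[C@@H]4CC=C)[C@@H]23 | intermediate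
17 | oxepane alcohol: 3,16-ether closed, 4-OH, 4-allyl chain and 9-methallyl still open; (1R,2S,3S,4R,9S,10S,14R,15R) | O[C@H](CC=C)[C@]1(C)OC[C@H](C)[C@H]2C(=O)C=C(C)[C@H]3[C@H](CC(C)=C)O[C@H]1[C@@H]23 | intermediate
18 | oxepane butanoate: 4-O-butanoyl derivative of 17; (1R,2S,3S,4R,9S,10S,14R,15R) | CCCC(=O)O[C@H](CC=C)[C@]1(C)OC[C@H](C)[C@H]2C(=O)C=C(C)[C@H]3[C@H](CC(C)=C)O[C@H]1[C@@H]23 | intermediate
19 | CNP0271677.1: (1R,2S,3S,4R,6Z,9S,10S,14R,15R)-13-oxo-2,9:3,16-diepoxyeunicella-6,11-dien-4-yl butanoate | CCCC(=O)O[C@@H]1C/C=C(/C)C[C@@H]2O[C@H]3[C@@H]4[C@H]2C(C)=CC(=O)[C@@H]4[C@@H](C)CO[C@@]13C | target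

## Step count and risks

Total: 12 steps. Longest linear sequence: 10 steps (steps 1–3 and 6–12, from 1 to 19); the diene branch (steps 4–5) joins at step 6.

**Step 6 (Diels–Alder).** A 1,4-disubstituted diene and a γ-branched butenolide may react slowly, and the endo preference that sets C14 may be eroded. The fallback sets out from 6 and 9 and comes back at 10. It replaces the concerted cycloaddition by a stepwise polar annulation at low temperature: t-BuMe2SiNTf2 (5 mol %), CH2Cl2, −78 °C. Mukaiyama–Michael addition of C14 of 9 to C1 of 6, anti to the C2 chain and with silyl transfer, gives the open-chain silyl ketene acetal enone F1. In the same flask F1 closes by intramolecular Mukaiyama–Michael addition of C10 to the E-enone carbon C11, the silyl group returning to O13, to give 10. This fallback addresses rate rather than C14 selectivity, and C11 is planarised in step 9, so its configuration here is immaterial.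

**Step 10 (proposed vanadium step).** Direction over a six-atom tether is unproven, and the epoxide face or the 7-exo closure may not follow the plan. The fallback uses known chemistry, sets out from 15 and comes back at 17. Reagent-controlled Shi epoxidation of the trisubstituted olefin (D-fructose-derived Shi ketone, 2KHSO5·KHSO4·K2SO4, K2CO3, MeCN/dimethoxymethane/H2O, 0 °C) gives epoxide 16, now isolated. The catalyst sense is chosen by analogy with 1-phenylcyclohexene. Camphorsulfonic acid (10 mol %, CH2Cl2, 0 °C) then effects the acid-catalysed opening at the tertiary carbon by the C16 hydroxyl to give 17. This detour makes no compound outside the list (F0).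

**Step 12 (ring-closing metathesis).** Closing a nine-membered ring with a trisubstituted olefin on the rigid tetracycle may be slow or give dimers. The fallback sets out from 14 (isolated by stopping step 9 before the HF stage) and comes back at 19. It closes the oxonene before the oxepane, on a more flexible tricycle:
- Shi epoxidation as above gives the epoxide silyl ether F2.
- Metathesis with the same ruthenium catalyst gives the ring-closed epoxide F3.
- HF·pyridine in THF, then camphorsulfonic acid if needed, removes the silyl group and lets O16 open the epoxide at C3 to give the 4-hydroxy tetracycle F4.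
- Butanoylation as in step 11 gives 19.

## Further compounds

F1 | step 6 | open-chain silyl ketene acetal enone (C14–C1 bond formed; 1R,2S,14R,15R) | CC(C)(C)[Si](C)(C)OC[C@H](C)[C@@H](C(=O)/C=C/C)[C@H]1C=C(O[Si](C)(C)C(C)(C)C)O[C@@H]1/C(C)=C\CC=C
F0 | step 10 | none | none
F2 | step 12 | (3R,4R)-epoxide of 14 (16-OTBS) | CC(C)(C)[Si](C)(C)OC[C@H](C)[C@H]2C(=O)C=C(C)[C@H]3[C@H](CC(C)=C)O[C@H]([C@]4(C)O[C@@H]4CC=C)[C@@H]23
F3 | step 12 | ring-closed oxonene epoxide, 16-OTBS (1R,2S,3R,4R,6Z,9S,10S,14R,15R) | CC(C)(C)[Si](C)(C)OC[C@H](C)[C@H]2C(=O)C=C(C)[C@H]3[C@H](C/C(C)=C\C[C@H]4O[C@]45C)O[C@H]5[C@@H]23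
F4 | step 12 | 4-hydroxy tetracycle (target lacking the butanoyl group) | O[C@@H]1C/C=C(/C)C[C@@H]2O[C@H]3[C@@H]4[C@H]2C(C)=CC(=O)[C@@H]4[C@@H](C)CO[C@@]13C
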